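**Retrosynthetic overview**
1. Target 32 ⇒ ester C–O bond between fragment A acid 29 and the primary hydroxyl of fragment B diol 18; the PMB ethers and the tert-butyl ester fall in one final acidolysis.
2. 18 ⇐ seven-membered lactone by ring-closing metathesis of acrylate ester 16 ⇐ cis acid–aldehyde 13 (Wittig methylenation, O-alkylation).
3. 29 ⇐ enantiomeric acid–aldehyde 23: side chain by oxa-Michael/HWE olefination, ring alkene by β-lactone decarboxylation (the carboxyl carbon is excised).
4. 13 and 23 ⇐ ozonolysis of siloxycyclobutenes 11 and 21 ⇐ convex-face hydroxymethylation ⇐ key [2+2] cycloaddition of siloxyalkyne 7 to (S)- or (R)-cryptone (cis-fused, anti to isopropyl).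
5. Ring order: cyclohexane rings bought in cryptone → cyclobutene (cycloaddition, later cleaved) → lactone ring of fragment B (metathesis); fragment A keeps only its bought ring.

Assumption: both enantiomers of cryptone (8 and 19) are taken as purchasable chiral-pool terpene ketones; PMB = 4-methoxybenzyl.

**Route**

Step 1
Reactants: 1 tributyl(iodomethyl)stannane; 2 4-methoxybenzyl alcohol
Product: 3 tributyl{[(4-methoxybenzyl)oxy]methyl}stannane
Conditions: NaH, THF/DMF, 0 °C → rt
Reagents that add atoms: none
Why: Williamson ether synthesis in which the sodium alkoxide of 2 displaces iodide from the unhindered iodomethyl carbon (SN2); no stereocentre is involved.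

Step 2
Reactants: 4 acetylene
Product: 7 (triisopropylsilyloxy)ethyne, via lithium acetylide 5 (not isolated), via lithium ethynolate 6 (not isolated)
Conditions: n-BuLi, THF, −78 °C; LiOOt-Bu (from t-BuOOH and LiN(SiMe3)2), −78 → −20 °C; i-Pr3SiOTf, −78 °C; cold pentane/H2O work-up, used at once
Reagents that add atoms: tert-butyl hydroperoxide, CC(C)(C)OO; triisopropylsilyl trifluoromethanesulfonate, CC(C)[Si](C(C)C)(C(C)C)OS(=O)(=O)C(F)(F)F
Why: Lithium tert-butyl peroxide transfers an electrophilic oxygen to the acetylide carbon (oxidation of a carbanion to the ynolate) and the bulky silyl triflate then reacts on oxygen (O-silylation of an ynolate); no stereocentre is involved.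

Step 3
Reactants: 8 (S)-(+)-cryptone; 7 (triisopropylsilyloxy)ethyne
Product: 9 cis-fused 5-isopropyl-8-(triisopropylsilyloxy)bicyclo[4.2.0]oct-7-en-2-one of the (S)-cryptone series (cyclobutene trans to isopropyl)
Conditions: AgNTf2 (10 mol %), CH2Cl2, −20 °C → rt
Reagents that add atoms: none
Why: Silver-catalysed Ficini-type [2+2] cycloaddition of a siloxyalkyne to an enone, in which the unsubstituted alkyne carbon attacks the β-carbon anti to the adjacent isopropyl group and the siloxy-bearing carbon then closes onto the α-carbon from the same face, so both new stereocentres (cis ring fusion, four-membered ring trans to isopropyl) are set by the bought one.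

Step 4
Reactants: 3 tributyl{[(4-methoxybenzyl)oxy]methyl}stannane
Product: 10 (4-methoxybenzyloxy)methyllithium (one batch, kept as a THF solution at −78 °C and used at once in steps 5 and 12)
Conditions: n-BuLi, THF, −78 °C, 15 min
Reagents that add atoms: n-butyllithium, [Li]CCCC
Why: Tin–lithium exchange (Still's α-alkoxymethyllithium) is fast at −78 °C because the oxygen-stabilised carbanion is the best leaving group on tin, and the solution is stable for hours at that temperature, so a single batch is divided by pre-cooled cannula between the two enantiomeric ketones of steps 5 and 12, which are run side by side; no stereocentre is involved.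

Step 5
Reactants: 9 cis-fused siloxycyclobutene ketone of the (S)-cryptone series; 10 (4-methoxybenzyloxy)methyllithium
Product: 11 5-isopropyl-2-[(4-methoxybenzyloxy)methyl]-8-(triisopropylsilyloxy)bicyclo[4.2.0]oct-7-en-2-ol (OH cis to the cyclobutene)
Conditions: 10 (THF solution from step 4, 1.5 equiv), THF, −78 °C; H2O quench at −78 °C
Reagents that add atoms: none
Why: 1,2-Addition of the α-alkoxymethyllithium to the ketone from the convex face of the cis-bicyclo[4.2.0]octene (anti to the cyclobutene), so the new carbinol stereocentre carries OH cis and CH2OPMB trans to the four-membered ring; the cold quench avoids silyl migration.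

Step 6
Reactants: 11 tertiary alcohol of the (S)-cryptone series
Product: 13 6-formyl-2-hydroxy-5-isopropyl-2-[(4-methoxybenzyloxy)methyl]cyclohexane-1-carboxylic acid (CO2H and OH and CHO all cis; isopropyl trans to CHO), via triisopropylsilyl ester 12 (not isolated)
Conditions: O3, CH2Cl2, −78 °C (Sudan Red 7B end point); Me2S, −78 °C → rt; then AcOH/THF/H2O, rt
Reagents that add atoms: ozone, [O-][O+]=O
Why: Ozonolysis of the electron-rich silyl enol ether double bond (far faster than attack on the anisyl ring) opens the cyclobutene to a silyl ester and an aldehyde that keep their cis relationship, and aqueous acetic acid then hydrolyses the silyl ester; the formyl-bearing carbon already has its more stable equatorial configuration, so nothing epimerises.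

Step 7
Reactants: 13 cis acid–aldehyde
Product: 14 6-ethenyl-2-hydroxy-5-isopropyl-2-[(4-methoxybenzyloxy)methyl]cyclohexane-1-carboxylic acid (configuration as in 13)
Conditions: Ph3PCH3Br, KOt-Bu (excess), THF, 0 °C → rt; then cold 1 M HCl to pH 3
Reagents that add atoms: methyltriphenylphosphonium bromide, C[P+](c1ccccc1)(c1ccccc1)c1ccccc1.[Br-]
Why: Wittig methylenation with excess ylide (carboxylate and alkoxide are spectators) turns the aldehyde into the vinyl group without touching a stereocentre.

Step 8
Reactants: 14 vinyl acid; 15 tert-butyl 2-(bromomethyl)acrylate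
Product: 16 2-(tert-butoxycarbonyl)prop-2-en-1-yl ester of 14
Conditions: K2CO3, DMF, 0 °C → rt
Reagents that add atoms: none
Why: O-alkylation of the potassium carboxylate by the activated allylic bromide (SN2 or SN2', same product) esterifies the hindered acid without acyl activation and leaves the tertiary alcohol alone; no stereocentre is involved.

Step 9
Reactants: 16 acrylate ester
Product: 17 tert-butyl (5aR,6S,9R,9aS)-9-hydroxy-6-isopropyl-9-[(4-methoxybenzyloxy)methyl]-1-oxo-1,3,5a,6,7,8,9,9a-octahydro-2-benzoxepine-4-carboxylate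
Conditions: second-generation Hoveyda–Grubbs catalyst (C31H38Cl2N2ORu, 10 mol %), toluene (0.005 M), 80 °C
Reagents that add atoms: none
Why: Ring-closing olefin metathesis between the vinyl group and the 1,1-disubstituted acrylate closes the seven-membered lactone with loss of ethene, and the ring forces the CH2O carbon cis to the ring-fusion carbon, which is the alkene geometry of the target; the cis ring-fusion stereocentres are kept.

Step 10
Reactants: 17 PMB-protected lactone
Product: 18 tert-butyl (5aR,6S,9R,9aS)-9-hydroxy-9-(hydroxymethyl)-6-isopropyl-1-oxo-1,3,5a,6,7,8,9,9a-octahydro-2-benzoxepine-4-carboxylate (fragment B diol)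
Conditions: DDQ, CH2Cl2/pH 7 buffer (10:1), 0 °C → rt
Reagents that add atoms: none
Why: Oxidative cleavage of the PMB ether by DDQ (hydride abstraction, hydrolysis of the oxocarbenium ion) frees the primary alcohol without touching ester, lactone, alkene or stereocentres.

Step 11
Reactants: 19 (R)-(−)-cryptone; 7 (triisopropylsilyloxy)ethyne
Product: 20 enantiomer of 9
Conditions: AgNTf2 (10 mol %), CH2Cl2, −20 °C → rt
Reagents that add atoms: none
Why: The same silver-catalysed Ficini-type [2+2] cycloaddition as in step 3 on the enantiomeric enone, again anti to isopropyl and cis-fused, so the mirror-image stereocentres follow from the bought (R) centre.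

Step 12
Reactants: 20 enantiomer of 9; 10 (4-methoxybenzyloxy)methyllithium
Product: 21 enantiomer of 11
Conditions: 10 (THF solution from step 4, 1.5 equiv), THF, −78 °C; H2O quench at −78 °C
Reagents that add atoms: none
Why: As in step 5, convex-face 1,2-addition of the α-alkoxymethyllithium sets the carbinol centre with OH cis to the cyclobutene.

Step 13
Reactants: 21 enantiomer of 11
Product: 23 enantiomer of 13, via triisopropylsilyl ester 22 (not isolated)
Conditions: O3, CH2Cl2, −78 °C (Sudan Red 7B end point); Me2S, −78 °C → rt; then AcOH/THF/H2O, rt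
Reagents that add atoms: ozone, [O-][O+]=O
Why: As in step 6, ozonolysis of the silyl enol ether and hydrolysis of the silyl ester give the cis acid–aldehyde without change at any stereocentre.

Step 14
Reactants: 23 enantiomer of 13; 2 4-methoxybenzyl alcohol; 24 trimethyl 2-phosphonoacrylate
Product: 26 2-hydroxy-5-isopropyl-6-{(E)-3-methoxy-2-[(4-methoxybenzyloxy)methyl]-3-oxoprop-1-en-1-yl}-2-[(4-methoxybenzyloxy)methyl]cyclohexane-1-carboxylic acid (ring configuration as in 23), via sodium phosphonate 25 (not isolated)
Conditions: 2, NaH, THF, 0 °C; 24, 0 °C, 30 min; then sodium salt of 23 (NaH, THF), 0 °C → rt; cold 1 M HCl to pH 3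
Reagents that add atoms: none
Why: Tandem oxa-Michael addition and Horner–Wadsworth–Emmons olefination, in which the alkoxide of 2 adds to the vinylphosphonate and the stabilised phosphonate anion 25 olefinates the α-branched aldehyde to the (E)-trisubstituted acrylate (ester trans to the ring, the thermodynamically favoured geometry), leaving the ring stereocentres untouched.

Step 15
Reactants: 26 hydroxy acid
Product: 28 methyl (E)-3-[(1R,6R)-6-isopropyl-3-{[(4-methoxybenzyl)oxy]methyl}cyclohex-2-en-1-yl]-2-{[(4-methoxybenzyl)oxy]methyl}prop-2-enoate, via cis-fused beta-lactone 27 (not isolated)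
Conditions: PhSO2Cl, pyridine, 0 °C, 16 h; extractive work-up; toluene, 110 °C
Reagents that add atoms: none
Why: Adam β-lactone route to alkenes, in which sulfonyl activation of the acid lets the cis tertiary hydroxyl close the β-lactone with retention and thermal [2+2] cycloreversion expels CO2 to place the ring double bond regiospecifically between the former carbinol and carboxyl-bearing carbons, deleting these two stereocentres.

Step 16
Reactants: 28 methyl ester
Product: 29 (E)-3-[(1R,6R)-6-isopropyl-3-{[(4-methoxybenzyl)oxy]methyl}cyclohex-2-en-1-yl]-2-{[(4-methoxybenzyl)oxy]methyl}prop-2-enoic acid (fragment A acid)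
Conditions: LiOH, THF/MeOH/H2O, 0 °C → rt; then 1 M HCl to pH 3
Reagents that add atoms: lithium hydroxide, [Li+].[OH-]
Why: Saponification (acyl–oxygen cleavage) of the only ester with cold LiOH, mild enough to leave the doubly allylic stereocentre and the alkene positions alone.

Step 17
Reactants: 29 fragment A acid; 18 fragment B diol
Product: 31 ester of 29 and the primary hydroxyl of 18 (bis-PMB tert-butyl ester of the target), via mixed anhydride 30 (not isolated)
Conditions: 2,4,6-trichlorobenzoyl chloride, Et3N, THF, 0 °C; then 18, DMAP, toluene, rt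
Reagents that add atoms: none
Why: Yamaguchi esterification, in which the mixed anhydride transfers the acyl group via DMAP to the primary neopentyl hydroxyl of 18 while the tertiary hydroxyl is too hindered to react; no stereocentre is affected.

Step 18
Reactants: 31 protected target
Product: 32 CNP0361406.3 (target)
Conditions: TFA/CH2Cl2 (1:4), anisole, 0 °C → rt; aq. NaHCO3, then re-acidify to pH 3
Reagents that add atoms: none
Why: Acidolysis in which TFA cleaves the tert-butyl ester by loss of 2-methylpropene and both PMB ethers by way of the 4-methoxybenzyl cation that anisole traps (Friedel–Crafts), with an exposure short and mild enough to leave the tertiary alcohol, lactone, ester link and stereocentres intact.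

**Compound list**
1 | tributyl(iodomethyl)stannane | CCCC[Sn](CCCC)(CCCC)CI | starting material
2 | 4-methoxybenzyl alcohol | COc1ccc(CO)cc1 | starting material
3 | tributyl{[(4-methoxybenzyl)oxy]methyl}stannane | CCCC[Sn](CCCC)(CCCC)COCc1ccc(OC)cc1 | intermediate
4 | acetylene | C#C | starting material
5 | lithium acetylide | [Li]C#C | intermediate
6 | lithium ethynolate | [Li]OC#C | intermediate
7 | (triisopropylsilyloxy)ethyne | C#CO[Si](C(C)C)(C(C)C)C(C)C | intermediate
8 | (S)-(+)-cryptone, (4S)-4-isopropylcyclohex-2-en-1-one | O=C1CC[C@@H](C(C)C)C=C1 | starting material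
9 | cis-fused 5-isopropyl-8-(triisopropylsilyloxy)bicyclo[4.2.0]oct-7-en-2-one, (S)-cryptone series, cyclobutene trans to isopropyl | O=C1CC[C@@H](C(C)C)[C@@H]2C=C(O[Si](C(C)C)(C(C)C)C(C)C)[C@@H]21 | intermediate
10 | (4-methoxybenzyloxy)methyllithium (THF solution at −78 °C) | [Li]COCc1ccc(OC)cc1 | intermediate
11 | 5-isopropyl-2-[(4-methoxybenzyloxy)methyl]-8-(triisopropylsilyloxy)bicyclo[4.2.0]oct-7-en-2-ol, OH cis to the cyclobutene | COc1ccc(COC[C@@]2(O)CC[C@@H](C(C)C)[C@@H]3C=C(O[Si](C(C)C)(C(C)C)C(C)C)[C@@H]32)cc1 | intermediate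
12 | triisopropylsilyl ester of 13 | COc1ccc(COC[C@@]2(O)CC[C@@H](C(C)C)[C@H](C=O)[C@@H]2C(=O)O[Si](C(C)C)(C(C)C)C(C)C)cc1 | intermediate
13 | 6-formyl-2-hydroxy-5-isopropyl-2-[(4-methoxybenzyloxy)methyl]cyclohexane-1-carboxylic acid, CO2H/OH/CHO all cis, isopropyl trans to CHO | COc1ccc(COC[C@@]2(O)CC[C@@H](C(C)C)[C@H](C=O)[C@@H]2C(=O)O)cc1 | intermediate
14 | 6-ethenyl-2-hydroxy-5-isopropyl-2-[(4-methoxybenzyloxy)methyl]cyclohexane-1-carboxylic acid, configuration as in 13 | COc1ccc(COC[C@@]2(O)CC[C@@H](C(C)C)[C@H](C=C)[C@@H]2C(=O)O)cc1 | intermediate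
15 | tert-butyl 2-(bromomethyl)acrylate | C=C(CBr)C(=O)OC(C)(C)C | starting material
16 | 2-(tert-butoxycarbonyl)prop-2-en-1-yl ester of 14 | COc1ccc(COC[C@@]2(O)CC[C@@H](C(C)C)[C@H](C=C)[C@@H]2C(=O)OCC(=C)C(=O)OC(C)(C)C)cc1 | intermediate
17 | tert-butyl (5aR,6S,9R,9aS)-9-hydroxy-6-isopropyl-9-[(4-methoxybenzyloxy)methyl]-1-oxo-1,3,5a,6,7,8,9,9a-octahydro-2-benzoxepine-4-carboxylate | COc1ccc(COC[C@@]2(O)CC[C@@H](C(C)C)[C@@H]3C=C(C(=O)OC(C)(C)C)COC(=O)[C@@H]32)cc1 | intermediate
18 | tert-butyl (5aR,6S,9R,9aS)-9-hydroxy-9-(hydroxymethyl)-6-isopropyl-1-oxo-1,3,5a,6,7,8,9,9a-octahydro-2-benzoxepine-4-carboxylate (fragment B diol) | OC[C@@]1(O)CC[C@@H](C(C)C)[C@@H]2C=C(C(=O)OC(C)(C)C)COC(=O)[C@@H]21 | intermediate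
19 | (R)-(−)-cryptone, (4R)-4-isopropylcyclohex-2-en-1-one | O=C1CC[C@H](C(C)C)C=C1 | starting material
20 | enantiomer of 9 | O=C1CC[C@H](C(C)C)[C@H]2C=C(O[Si](C(C)C)(C(C)C)C(C)C)[C@H]21 | intermediate
21 | enantiomer of 11 | COc1ccc(COC[C@]2(O)CC[C@H](C(C)C)[C@H]3C=C(O[Si](C(C)C)(C(C)C)C(C)C)[C@H]32)cc1 | intermediate
22 | enantiomer of 12 | COc1ccc(COC[C@]2(O)CC[C@H](C(C)C)[C@@H](C=O)[C@H]2C(=O)O[Si](C(C)C)(C(C)C)C(C)C)cc1 | intermediate
23 | enantiomer of 13 | COc1ccc(COC[C@]2(O)CC[C@H](C(C)C)[C@@H](C=O)[C@H]2C(=O)O)cc1 | intermediate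
24 | trimethyl 2-phosphonoacrylate, methyl 2-(dimethoxyphosphoryl)prop-2-enoate | C=C(C(=O)OC)P(=O)(OC)OC | starting material
25 | sodium salt of methyl 2-(dimethoxyphosphoryl)-3-(4-methoxybenzyloxy)propanoate | COC(=O)[C-](COCc1ccc(OC)cc1)P(=O)(OC)OC.[Na+] | intermediate
26 | 2-hydroxy-5-isopropyl-6-{(E)-3-methoxy-2-[(4-methoxybenzyloxy)methyl]-3-oxoprop-1-en-1-yl}-2-[(4-methoxybenzyloxy)methyl]cyclohexane-1-carboxylic acid, ring configuration as in 23 | COc1ccc(COC[C@]2(O)CC[C@H](C(C)C)[C@@H](/C=C(\COCc3ccc(OC)cc3)C(=O)OC)[C@H]2C(=O)O)cc1 | intermediate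
27 | cis-fused beta-lactone of 26 | COc1ccc(COC[C@]23CC[C@H](C(C)C)[C@@H](/C=C(\COCc4ccc(OC)cc4)C(=O)OC)[C@H]2C(=O)O3)cc1 | intermediate
28 | methyl (E)-3-[(1R,6R)-6-isopropyl-3-{[(4-methoxybenzyl)oxy]methyl}cyclohex-2-en-1-yl]-2-{[(4-methoxybenzyl)oxy]methyl}prop-2-enoate | CC(C)[C@H]1CCC(COCc2ccc(OC)cc2)=C[C@@H]1/C=C(\COCc3ccc(OC)cc3)C(=O)OC | intermediate
29 | (E)-3-[(1R,6R)-6-isopropyl-3-{[(4-methoxybenzyl)oxy]methyl}cyclohex-2-en-1-yl]-2-{[(4-methoxybenzyl)oxy]methyl}prop-2-enoic acid (fragment A acid) | CC(C)[C@H]1CCC(COCc2ccc(OC)cc2)=C[C@@H]1/C=C(\COCc3ccc(OC)cc3)C(=O)O | intermediate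
30 | mixed anhydride of 29 and 2,4,6-trichlorobenzoic acid | CC(C)[C@H]1CCC(COCc2ccc(OC)cc2)=C[C@@H]1/C=C(\COCc3ccc(OC)cc3)C(=O)OC(=O)c4c(Cl)cc(Cl)cc4Cl | intermediate
31 | ester of 29 with the primary hydroxyl of 18 (bis-PMB tert-butyl ester of the target) | CC(C)[C@H]1CCC(COCc2ccc(OC)cc2)=C[C@@H]1/C=C(\COCc3ccc(OC)cc3)C(=O)OC[C@@]4(O)CC[C@@H](C(C)C)[C@@H]5C=C(C(=O)OC(C)(C)C)COC(=O)[C@@H]54 | intermediate
32 | CNP0361406.3 | CC(C)[C@H]1CCC(CO)=C[C@@H]1/C=C(\CO)C(=O)OC[C@@]1(O)CC[C@@H](C(C)C)[C@@H]2C=C(C(=O)O)COC(=O)[C@@H]21 | target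

**Step count**
Total: 18 steps. Longest linear sequence: 10 steps (4 → 7 → 9 → 11 → 13 → 14 → 16 → 17 → 18 → 31 → 32; steps 2, 3, 5–10, 17 and 18).

**Three steps most likely to fail, with fallbacks**

Step 3 (and its mirror image, step 11). The terminal silyl ynol ether 7 is labile, and its silver-catalysed cycloaddition to a γ-branched cyclohexenone is an extension of what is known for substituted siloxyalkynes. The fallback is the classical enone–allene photocycloaddition, which needs neither 7 nor silver. It sets out from 8: irradiation (Pyrex-filtered mercury lamp, THF, −78 °C) with propa-1,2-diene gives the head-to-head adduct, the cis-fused 8-methylidene ketone F1, whose minor syn isomer is removed by chromatography. Reagent 10 (the cold solution from step 4) adds from the convex face to give the tertiary alcohol F2. Ozonolysis (O3; Me2S) of the exocyclic methylidene gives the cyclobutanone F3. Me3SiOTf/Et3N silylates the tertiary hydroxyl and enolises the cyclobutanone toward its CH2 to give the bis(trimethylsilyl) compound F4. A second ozonolysis (O3; Me2S; aqueous acidic work-up) cleaves the silyl enol ether and comes back to the route at 13. For step 11 the same sequence sets out from 19 and runs through the enantiomeric photoadduct F5, the tertiary alcohol F6, the cyclobutanone F7 and the bis(trimethylsilyl) compound F8 to come back at 23.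

Step 9. Ring-closing metathesis has to join a hindered vinyl group to an electron-poor 1,1-disubstituted alkene in a seven-membered ring. The fallback builds the same ring by olefination and sets out from 13. With Cs2CO3 and tert-butyl 2-(diethoxyphosphoryl)acrylate in MeCN, the caesium carboxylate adds in oxa-Michael fashion to give the phosphonate ester F9. Its anion then closes onto the neighbouring aldehyde by intramolecular Horner–Wadsworth–Emmons reaction, which comes back to the route at 17 and bypasses 14 and 16.

Step 14. The alkoxide addition to the vinylphosphonate is reversible, the substrate carries a free carboxylate, and the E/Z ratio of the trisubstituted alkene is not assured. The fallback replaces the in-flask phosphonate by a preformed, isolable phosphorane and sets out from 23. Methyl 3-(4-methoxybenzyloxy)-2-(triphenylphosphoranylidene)propanoate F10 is made from methyl (triphenylphosphoranylidene)acetate (2 equiv) and 4-methoxybenzyl chloromethyl ether. Heating F10 with the triethylammonium salt of 23 in toluene gives a base-free, E-selective Wittig olefination that comes back to the route at 26.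

**Further compounds**
F1 | step 3 | cis-fused 5-isopropyl-8-methylidenebicyclo[4.2.0]octan-2-one of the (S)-cryptone series (four-membered ring trans to isopropyl) | O=C1CC[C@@H](C(C)C)[C@@H]2CC(=C)[C@@H]21
F2 | step 3 | 5-isopropyl-2-[(4-methoxybenzyloxy)methyl]-8-methylidenebicyclo[4.2.0]octan-2-ol (OH cis to the four-membered ring) | COc1ccc(COC[C@@]2(O)CC[C@@H](C(C)C)[C@@H]3CC(=C)[C@@H]32)cc1
F3 | step 3 | 2-hydroxy-5-isopropyl-2-[(4-methoxybenzyloxy)methyl]bicyclo[4.2.0]octan-8-one | COc1ccc(COC[C@@]2(O)CC[C@@H](C(C)C)[C@@H]3CC(=O)[C@@H]32)cc1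
F4 | step 3 | 5-isopropyl-2-[(4-methoxybenzyloxy)methyl]-2,8-bis(trimethylsilyloxy)bicyclo[4.2.0]oct-7-ene | COc1ccc(COC[C@@]2(O[Si](C)(C)C)CC[C@@H](C(C)C)[C@@H]3C=C(O[Si](C)(C)C)[C@@H]32)cc1
F5 | step 11 | enantiomer of F1 | O=C1CC[C@H](C(C)C)[C@H]2CC(=C)[C@H]21
F6 | step 11 | enantiomer of F2 | COc1ccc(COC[C@]2(O)CC[C@H](C(C)C)[C@H]3CC(=C)[C@H]32)cc1
F7 | step 11 | enantiomer of F3 | COc1ccc(COC[C@]2(O)CC[C@H](C(C)C)[C@H]3CC(=O)[C@H]32)cc1
F8 | step 11 | enantiomer of F4 | COc1ccc(COC[C@]2(O[Si](C)(C)C)CC[C@H](C(C)C)[C@H]3C=C(O[Si](C)(C)C)[C@H]32)cc1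
F9 | step 9 | 2-(tert-butoxycarbonyl)-2-(diethoxyphosphoryl)ethyl ester of 13 | COc1ccc(COC[C@@]2(O)CC[C@@H](C(C)C)[C@H](C=O)[C@@H]2C(=O)OCC(C(=O)OC(C)(C)C)P(=O)(OCC)OCC)cc1
F10 | step 14 | methyl 3-(4-methoxybenzyloxy)-2-(triphenylphosphoranylidene)propanoate | COC(=O)C(COCc1ccc(OC)cc1)=P(c1ccccc1)(c1ccccc1)c1ccccc1
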